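The route rests on cutting the bond between the stereogenic carbon C-3 of the cyclohexanone ring and the first CH2 of the side chain. C-3 and the exocyclic methylidene on ring carbon C-4 form an allyl unit, so the bond is made by a copper-catalysed enantioselective SN2′ (γ-selective) allyl–alkyl coupling. The precursors are an achiral 4-(chloromethyl)cyclohex-3-enone with an endocyclic alkene and a primary alkyl-9-BBN made in the flask by hydroboration of a 1,3-diene that already carries the 4-coumarinyl ether. In one operation the step joins both halves, creates the (R) centre, shifts the alkene into the exocyclic position and gives the target.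

Key step: step 9

Remark on the chemistry: the sense of asymmetric induction of the copper/bisphosphine catalyst on this cyclic allyl chloride cannot be predicted with certainty, so "DTBM-SEGPHOS" stands for whichever ligand antipode gives the (R) centre.

Step 1
Reactants: 1 2,2-dimethylcyclohexane-1,3-dione
Product: 2 6,6-dimethyl-1,4-dioxaspiro[4.5]decan-7-one
Conditions: ethylene glycol (1.1 equiv), p-TsOH (cat.), benzene, reflux, Dean–Stark
Reagents that add atoms: ethylene glycol, OCCO
Why: Acid-catalysed ketalisation with azeotropic water removal should stop at the mono-dioxolane, because the remaining carbonyl is then flanked by the quaternary carbon and the ketal and reacts much more slowly.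

Step 2
Reactants: 2 6,6-dimethyl-1,4-dioxaspiro[4.5]decan-7-one
Product: 5 6,6-dimethyl-8-methylidene-1,4-dioxaspiro[4.5]decan-7-one, via Mannich base 3 (not isolated), via trimethylammonium iodide 4 (not isolated)
Conditions: LDA, THF, −78 °C; Me2N=CH2+ I−, −78 °C → rt; then MeI, rt; then aq. NaHCO3, CH2Cl2, rt
Reagents that add atoms: Eschenmoser's salt (N,N-dimethylmethyleneiminium iodide), C=[N+](C)C.[I-]
Why: The ketone has α-hydrogens only at C-8, so its lithium enolate undergoes a Mannich reaction with Eschenmoser's salt, and N-methylation followed by E1cB loss of trimethylamine gives the α-methylene ketone (Eschenmoser methylenation).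

Step 3
Reactants: 5 6,6-dimethyl-8-methylidene-1,4-dioxaspiro[4.5]decan-7-one
Product: 6 6,6-dimethyl-8-methylidene-1,4-dioxaspiro[4.5]decan-7-ol (racemic)
Conditions: NaBH4, CeCl3·7H2O, MeOH, −78 → 0 °C
Reagents that add atoms: none
Why: Luche reduction delivers hydride 1,2 to the enone carbonyl, and the carbinol centre is formed as a racemate, which does not matter because it is erased in step 5.

Step 4
Reactants: 6 6,6-dimethyl-8-methylidene-1,4-dioxaspiro[4.5]decan-7-ol
Product: 7 3-hydroxy-2,2-dimethyl-4-methylidenecyclohexan-1-one (racemic)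
Conditions: 1 M aq. HCl, THF, rt
Reagents that add atoms: water, O
Why: Mild acetal hydrolysis frees the ketone, the quaternary α-carbon excludes β-elimination of the hydroxyl group, and the neopentylic allylic alcohol should not ionise under these conditions.

Step 5
Reactants: 7 3-hydroxy-2,2-dimethyl-4-methylidenecyclohexan-1-one
Product: 9 4-(chloromethyl)-2,2-dimethylcyclohex-3-en-1-one, via allylic chlorosulfite 8 (not isolated)
Conditions: SOCl2 (1.2 equiv), Et2O, 0 °C → rt
Reagents that add atoms: thionyl chloride, O=S(Cl)Cl
Why: Without base the chlorosulfite of the hindered secondary allylic alcohol should collapse by the SNi′ pathway with allylic transposition, giving the primary chloride and the more substituted ring alkene, since direct substitution at the neopentylic carbon is disfavoured.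

Step 6
Reactants: 10 1-(2-hydroxy-6-methylphenyl)ethan-1-one
Product: 11 4-hydroxy-5-methyl-2H-chromen-2-one
Conditions: NaH (3 equiv), diethyl carbonate, toluene, 110 °C; then aq. HCl
Reagents that add atoms: diethyl carbonate, CCOC(=O)OCC
Why: Claisen-type C-acylation of the ketone enolate by diethyl carbonate followed by lactonisation onto the phenoxide is the standard 4-hydroxycoumarin synthesis from a 2-hydroxyacetophenone, and the 6-methyl group ends at C-5.

Step 7
Reactants: 11 4-hydroxy-5-methyl-2H-chromen-2-one; 12 (2E)-3-methylpent-2-en-4-yn-1-ol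
Product: 13 5-methyl-4-{[(2E)-3-methylpent-2-en-4-yn-1-yl]oxy}-2H-chromen-2-one
Conditions: PPh3, DIAD, THF, 0 °C → rt
Reagents that add atoms: none
Why: In this Mitsunobu reaction the acidic 4-hydroxycoumarin (a vinylogous carboxylic acid) is O-alkylated by SN2 attack at the primary CH2 of the oxyphosphonium ion, so the (E) alkene geometry is not touched.

Step 8
Reactants: 13 5-methyl-4-{[(2E)-3-methylpent-2-en-4-yn-1-yl]oxy}-2H-chromen-2-one
Product: 14 5-methyl-4-{[(2E)-3-methylpenta-2,4-dien-1-yl]oxy}-2H-chromen-2-one
Conditions: H2 (1 atm), Lindlar catalyst, quinoline, EtOAc, rt, stopped after 1 equiv H2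
Reagents that add atoms: none
Why: Lindlar semi-hydrogenation reduces the terminal alkyne to the vinyl group and should stop at the 1,3-diene, while the trisubstituted (E) alkene, the allylic ether and the coumarin are left alone by the poisoned catalyst.

Step 9
Reactants: 14 5-methyl-4-{[(2E)-3-methylpenta-2,4-dien-1-yl]oxy}-2H-chromen-2-one; 9 4-(chloromethyl)-2,2-dimethylcyclohex-3-en-1-one
Product: 16 4-{[(2E)-5-[(1R)-2,2-dimethyl-6-methylidene-3-oxocyclohexyl]-3-methylpent-2-en-1-yl]oxy}-5-methyl-2H-chromen-2-one, via B-alkyl-9-BBN 15 (not isolated)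
Conditions: 9-BBN dimer, THF, 0 → 50 °C (14 in slight excess over B–H); then KOMe (1.2 equiv), CuOTf·(toluene)0.5 (10 mol %), DTBM-SEGPHOS (10 mol %, the enantiomer that gives 16), 9 (1.0 equiv), 1,4-dioxane, 15 °C
Reagents that add atoms: none
Why: 9-BBN adds anti-Markovnikov to the monosubstituted terminal alkene of diene 14 (the trisubstituted alkene, the electron-poor coumarin C3=C4 and the lactone are much slower) to give the primary homoallylic borane 15, whose methoxide ate complex hands the alkyl group to the chiral bisphosphine–copper(I) centre. The alkylcopper attacks the ring CH (γ-carbon, C-3) of allylic chloride 9 anti to chloride in an SN2′ oxidative addition, and reductive elimination from the σ-allylcopper(III) forms the new C–C bond with the double bond now exocyclic. The closest known reaction type is the copper-catalysed enantioselective γ-selective allyl–alkyl coupling of alkyl-9-BBN reagents with primary allylic chlorides, together with the copper-catalysed asymmetric SN2′ alkylation of 1-(chloromethyl)cycloalkenes to 2-alkyl-methylidenecycloalkanes. No ring is closed. The one new stereocentre is set by the chiral ligand, which distinguishes the enantiotopic faces of the ring alkene of achiral 9, the gem-dimethyl carbon and the ketone giving no substrate bias. The step needs γ- over α-substitution, which the borate/copper(I) manifold with a chloride leaving group should provide, and attack on the allylic chloride and not on the allylic coumarinyl ether (a poorer leaving group on a γ,γ-disubstituted allyl unit) or the ketone (inert to alkylborates and alkylcopper, with no B–H left because 14 is in excess).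

Compound list
1 | 2,2-dimethylcyclohexane-1,3-dione | CC1(C)C(=O)CCCC1=O | starting material
2 | 6,6-dimethyl-1,4-dioxaspiro[4.5]decan-7-one | CC1(C)C(=O)CCCC12OCCO2 | intermediate
3 | 8-[(dimethylamino)methyl]-6,6-dimethyl-1,4-dioxaspiro[4.5]decan-7-one (racemic, not isolated) | CN(C)CC1CCC2(OCCO2)C(C)(C)C1=O | intermediate
4 | [(6,6-dimethyl-7-oxo-1,4-dioxaspiro[4.5]decan-8-yl)methyl]trimethylammonium iodide (racemic, not isolated) | C[N+](C)(C)CC1CCC2(OCCO2)C(C)(C)C1=O.[I-] | intermediate
5 | 6,6-dimethyl-8-methylidene-1,4-dioxaspiro[4.5]decan-7-one | C=C1CCC2(OCCO2)C(C)(C)C1=O | intermediate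
6 | 6,6-dimethyl-8-methylidene-1,4-dioxaspiro[4.5]decan-7-ol (racemic) | C=C1CCC2(OCCO2)C(C)(C)C1O | intermediate
7 | 3-hydroxy-2,2-dimethyl-4-methylidenecyclohexan-1-one (racemic) | C=C1CCC(=O)C(C)(C)C1O | intermediate
8 | 2,2-dimethyl-6-methylidene-3-oxocyclohexyl chlorosulfite (racemic, not isolated) | C=C1CCC(=O)C(C)(C)C1OS(=O)Cl | intermediate
9 | 4-(chloromethyl)-2,2-dimethylcyclohex-3-en-1-one | ClCC1=CC(C)(C)C(=O)CC1 | intermediate
10 | 1-(2-hydroxy-6-methylphenyl)ethan-1-one | CC(=O)c1c(C)cccc1O | starting material
11 | 4-hydroxy-5-methyl-2H-chromen-2-one | Cc1cccc2oc(=O)cc(O)c12 | intermediate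
12 | (2E)-3-methylpent-2-en-4-yn-1-ol | C#C/C(C)=C/CO | starting material
13 | 5-methyl-4-{[(2E)-3-methylpent-2-en-4-yn-1-yl]oxy}-2H-chromen-2-one | C#C/C(C)=C/COc1cc(=O)oc2cccc(C)c12 | intermediate
14 | 5-methyl-4-{[(2E)-3-methylpenta-2,4-dien-1-yl]oxy}-2H-chromen-2-one | C=C/C(C)=C/COc1cc(=O)oc2cccc(C)c12 | intermediate
15 | 4-{[(2E)-5-(9-borabicyclo[3.3.1]nonan-9-yl)-3-methylpent-2-en-1-yl]oxy}-5-methyl-2H-chromen-2-one (not isolated) | B1(CC/C(C)=C/COc2cc(=O)oc3cccc(C)c23)C2CCCC1CCC2 | intermediate
16 | 4-{[(2E)-5-[(1R)-2,2-dimethyl-6-methylidene-3-oxocyclohexyl]-3-methylpent-2-en-1-yl]oxy}-5-methyl-2H-chromen-2-one | C=C1CCC(=O)C(C)(C)[C@@H]1CC/C(C)=C/COc1cc(=O)oc2cccc(C)c12 | target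

Total step count: 9. Longest linear sequence: 6 steps (steps 1–5, then step 9).

Steps most likely to fail

Step 9 (key step). The γ-carbon is neopentylic, so the alkylcopper may instead attack the unhindered CH2–Cl terminus (α-substitution, giving the achiral endocyclic isomer). Facial discrimination by the ligand on this cyclic β,γ-disubstituted allyl unit may be low. The borate or methoxide may also attack the 4-alkoxycoumarin (transetherification or lactone opening), or the homoallylic borate may eliminate onto its own allylic coumarinyl ether. The fallback attaches the coumarin last and uses a Grignard reagent under copper/phosphoramidite catalysis, the variant established for 1-(chloromethyl)cycloalkenes. It sets out from 9 and 12 and comes back to the route at 16. Chloride 9 is ketalised again (ethylene glycol, PPTS, benzene, reflux) to 8-(chloromethyl)-6,6-dimethyl-1,4-dioxaspiro[4.5]dec-7-ene F1. Alcohol 12 is silylated (TBSCl, imidazole) to tert-butyldimethyl{[(2E)-3-methylpent-2-en-4-yn-1-yl]oxy}silane F2 and semi-hydrogenated (Lindlar) to tert-butyldimethyl{[(2E)-3-methylpenta-2,4-dien-1-yl]oxy}silane F3. Hydroboration and oxidation (9-BBN; NaOH, H2O2) should give (3E)-5-[(tert-butyldimethylsilyl)oxy]-3-methylpent-3-en-1-ol F4, and bromination (CBr4, PPh3) {[(2E)-5-bromo-3-methylpent-2-en-1-yl]oxy}(tert-butyl)dimethylsilane F5. Magnesium in Et2O converts this into {(3E)-5-[(tert-butyldimethylsilyl)oxy]-3-methylpent-3-en-1-yl}magnesium bromide F6. Slow addition of F6 to F1 with CuTC and a chiral phosphoramidite (CH2Cl2, −78 °C) should give the SN2′ product tert-butyl{[(2E)-5-[(7R)-6,6-dimethyl-8-methylidene-1,4-dioxaspiro[4.5]decan-7-yl]-3-methylpent-2-en-1-yl]oxy}dimethylsilane F7. Aqueous HCl in THF removes the ketal and the silyl ether to give (3R)-3-[(3E)-5-hydroxy-3-methylpent-3-en-1-yl]-2,2-dimethyl-4-methylidenecyclohexan-1-one F8, and Mitsunobu reaction of F8 with 11 (PPh3, DIAD) gives 16.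

Step 5. Ionisation of the chlorosulfite may lead to substitution without the allylic shift, to a 1,2-methyl shift from the neighbouring quaternary carbon, or to addition of HCl to the methylidene group. The fallback separates transposition from chlorination. It sets out from 7 and comes back at 9. A catalytic oxorhenium 1,3-transposition (Ph3SiOReO3, Et2O, 0 °C) moves the hydroxyl by a [3,3] perrhenate shift to the thermodynamically preferred primary position, giving 4-(hydroxymethyl)-2,2-dimethylcyclohex-3-en-1-one F9. SN2 chlorination under non-ionising conditions (MsCl, LiCl, 2,4,6-collidine, DMF, 0 °C) then gives 9.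

Step 7. The 4-hydroxycoumarin anion is ambident, so alkylation may go to the lactone carbonyl oxygen (2-alkoxychromone) or to C-3, and the peri 5-methyl group makes O-4 less accessible. The fallback reverses the polarity so that the oxygen can only end at C-4. It sets out from 11 and 12 and comes back at 13. Compound 11 is converted with POCl3 (Et3N, reflux) into 4-chloro-5-methyl-2H-chromen-2-one F10, and addition–elimination of the sodium alkoxide of 12 (NaH, THF, 0 °C) at C-4 gives 13.

Further compounds
F1 | step 9 | 8-(chloromethyl)-6,6-dimethyl-1,4-dioxaspiro[4.5]dec-7-ene | ClCC1=CC(C)(C)C2(OCCO2)CC1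
F2 | step 9 | tert-butyldimethyl{[(2E)-3-methylpent-2-en-4-yn-1-yl]oxy}silane | C#C/C(C)=C/CO[Si](C)(C)C(C)(C)C
F3 | step 9 | tert-butyldimethyl{[(2E)-3-methylpenta-2,4-dien-1-yl]oxy}silane | C=C/C(C)=C/CO[Si](C)(C)C(C)(C)C
F4 | step 9 | (3E)-5-[(tert-butyldimethylsilyl)oxy]-3-methylpent-3-en-1-ol | OCC/C(C)=C/CO[Si](C)(C)C(C)(C)C
F5 | step 9 | {[(2E)-5-bromo-3-methylpent-2-en-1-yl]oxy}(tert-butyl)dimethylsilane | BrCC/C(C)=C/CO[Si](C)(C)C(C)(C)C
F6 | step 9 | {(3E)-5-[(tert-butyldimethylsilyl)oxy]-3-methylpent-3-en-1-yl}magnesium bromide | Br[Mg]CC/C(C)=C/CO[Si](C)(C)C(C)(C)C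
F7 | step 9 | tert-butyl{[(2E)-5-[(7R)-6,6-dimethyl-8-methylidene-1,4-dioxaspiro[4.5]decan-7-yl]-3-methylpent-2-en-1-yl]oxy}dimethylsilane | C=C1CCC2(OCCO2)C(C)(C)[C@@H]1CC/C(C)=C/CO[Si](C)(C)C(C)(C)C
F8 | step 9 | (3R)-3-[(3E)-5-hydroxy-3-methylpent-3-en-1-yl]-2,2-dimethyl-4-methylidenecyclohexan-1-one | C=C1CCC(=O)C(C)(C)[C@@H]1CC/C(C)=C/CO
F9 | step 5 | 4-(hydroxymethyl)-2,2-dimethylcyclohex-3-en-1-one | OCC1=CC(C)(C)C(=O)CC1
F10 | step 7 | 4-chloro-5-methyl-2H-chromen-2-one | Cc1cccc2oc(=O)cc(Cl)c12
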